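**Retrosynthetic overview**
- The 4-hydroxybenzoate and the C10 carbonyl are added last (esterification, allylic oxidation) to dauc-8-ene-4β,6α-diol 19. Its C6 carbinol comes from a hydroxyl-directed reduction of ketone 18.
- The route rests on one feature of the seven-membered ring: C7H2 lies between oxygen-bearing C6 and the C8=C9 alkene, and the C1–C10 bond lies across the ring from it. A C5=C6(O)/C8=C9 1,4-diene of this kind is the retron of a cis-divinylcyclopropane (C6–C7–C8) Cope rearrangement.
- Key disconnection: C1–C10, by [3,3] shift of the 1-cyclopentenyl-1-siloxy-2-methyl-2-vinylcyclopropane 15. O4 and O6 are joined by a di-tert-butylsilylene bridge in place of two separate silyl ethers, because the bridge decides which boat can be reached.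
- The cyclopropane comes from Simmons–Smith methylenation of the bridged (E)-enol ether of an α-alkynyl ketone (alkyne = masked vinyl). The ketone comes from propargylation and oxidation of the cyclopentenecarbaldehyde obtained by ozonolysis and aldol condensation of (S)-terpinen-4-ol.
- Ring order: five-membered ring (step 3), silicon bridge (step 8), cyclopropane (step 9), seven-membered ring (step 12).

Key step: step 12

Remarks on the chemistry
- Daucane numbering is used: C1 ring-fusion carbon with methyl, C4 isopropyl carbinol, C5 ring-fusion CH, C6 acyloxy CH, C7 CH2, C8 methyl-bearing alkene carbon, C9, C10 ketone. β is the face of the C1 methyl group and the C4 oxygen.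
- Assumption: the carbinol and propargylic centres made in step 6 are carried as a mixture of epimers, because steps 7 and 8 remove both.

Step 1
Reactants: 1 (S)-terpinen-4-ol
Product: 2 (S)-terpinen-4-ol triethylsilyl ether
Conditions: TESOTf, 2,6-lutidine, CH2Cl2, 0 °C → rt
Reagents that add atoms: triethylsilyl trifluoromethanesulfonate, CC[Si](CC)(CC)OS(=O)(=O)C(F)(F)F
Why: Silyl triflate/lutidine silylation of a tertiary alcohol; the C4 centre of the starting material is untouched and is the only source of chirality in the route.

Step 2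
Reactants: 2 (S)-terpinen-4-ol triethylsilyl ether
Product: 3 (3S)-6-oxo-3-(propan-2-yl)-3-(triethylsilyloxy)heptanal
Conditions: O3, CH2Cl2, −78 °C; then PPh3, −78 °C → rt
Reagents that add atoms: ozone, [O-][O+]=O
Why: Ozonolysis with reductive work-up cleaves the only alkene to the keto aldehyde; the silyl ether prevents hemiketal formation and no stereocentre is touched.

Step 3
Reactants: 3 (3S)-6-oxo-3-(propan-2-yl)-3-(triethylsilyloxy)heptanal
Product: 4 (5R)-2-methyl-5-(propan-2-yl)-5-(triethylsilyloxy)cyclopent-1-ene-1-carbaldehyde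
Conditions: piperidine (cat.), AcOH (cat.), toluene, rt → 50 °C
Reagents that add atoms: none
Why: Amine-catalysed intramolecular aldol condensation: the enamine of the aldehyde adds to the methyl ketone (five-membered ring closure) and dehydration gives the tetrasubstituted enal; no new stereocentre.

Step 4
Reactants: 4 (5R)-2-methyl-5-(propan-2-yl)-5-(triethylsilyloxy)cyclopent-1-ene-1-carbaldehyde
Product: 5 (5R)-5-hydroxy-2-methyl-5-(propan-2-yl)cyclopent-1-ene-1-carbaldehyde
Conditions: HF·pyridine, pyridine, THF, 0 °C → rt
Reagents that add atoms: none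
Why: Fluoride cleavage of the tertiary silyl ether frees O4 for the later silicon bridge; the conjugated aldehyde disfavours ionisation at C4.

Step 5
Reactants: 6 (±)-4-(trimethylsilyl)but-3-yn-2-ol
Product: 7 (±)-4-(trimethylsilyl)but-3-yn-2-yl methanesulfonate
Conditions: MsCl, Et3N, CH2Cl2, −78 → 0 °C
Reagents that add atoms: methanesulfonyl chloride, CS(=O)(=O)Cl
Why: Mesylation of a secondary propargylic alcohol; the centre is lost later, so the racemate is used.

Step 6
Reactants: 5 (5R)-5-hydroxy-2-methyl-5-(propan-2-yl)cyclopent-1-ene-1-carbaldehyde; 7 (±)-4-(trimethylsilyl)but-3-yn-2-yl methanesulfonate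
Product: 9 homopropargylic diol (C6 carbinol and C8 methyl centre as epimer mixture), via allenylindium reagent 8 (not isolated)
Conditions: PdCl2(dppf) (5 mol %; dppf = 1,1′-bis(diphenylphosphino)ferrocene), InI, THF/HMPA 3:1, rt
Reagents that add atoms: none
Why: Marshall propargylation: zerovalent palladium turns the mesylate into an allenylpalladium species that transmetallates to indium, and the allenylindium adds to the aldehyde by SE2′ to give the homopropargylic alcohol; the free hydroxyl is tolerated and the two new centres are erased in steps 7 and 8.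

Step 7
Reactants: 9 homopropargylic diol
Product: 10 α-alkynyl ketone (C8 epimers) with free C4 hydroxyl
Conditions: Dess–Martin periodinane, NaHCO3, CH2Cl2, 0 °C → rt
Reagents that add atoms: none
Why: Dess–Martin oxidation of the secondary allylic alcohol; the tertiary alcohol is inert and the buffered, non-basic medium avoids isomerisation to the allenyl ketone.

Step 8
Reactants: 10 α-alkynyl ketone
Product: 12 silylene-bridged (E)-dienol ether, via silyl triflate 11 (not isolated)
Conditions: t-Bu2Si(OTf)2, 2,6-lutidine, CH2Cl2, 0 °C → rt; then Et3N, 0 °C → rt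
Reagents that add atoms: di-tert-butylsilyl bis(trifluoromethanesulfonate), CC(C)(C)[Si](OS(=O)(=O)C(F)(F)F)(OS(=O)(=O)C(F)(F)F)C(C)(C)C
Why: Silylation of the tertiary alcohol followed by intramolecular soft enolisation (silyl triflate/amine) closes the six-membered O4–Si–O6 ring at the only α-hydrogen; the slim alkynyl group should take the crowded inner position next to the cyclopentene, which gives the (E)-enol ether (methyl cis to O6).

Step 9
Reactants: 12 silylene-bridged (E)-dienol ether
Product: 13 spiro siloxycyclopropane (silylalkynyl cis to cyclopentenyl; C8 on the α face)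
Conditions: Et2Zn, CH2I2, ClCH2CH2Cl, 0 °C → rt; pyridine quench
Reagents that add atoms: diiodomethane, ICI
Why: Furukawa–Simmons–Smith cyclopropanation of the silyl enol ether (the alkyne is inert and the twisted cyclopentene alkene is less nucleophilic), stereospecific so that alkynyl and cyclopentenyl stay cis; the bridge holds O6 on the face of O4, so methylene should add from the side away from the C4 isopropyl group and push C8 to the α face, which sets both cyclopropane centres.

Step 10
Reactants: 13 spiro siloxycyclopropane
Product: 14 terminal alkynyl cyclopropane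
Conditions: K2CO3 (cat.), MeOH, rt
Reagents that add atoms: none
Why: Methanolysis of the alkynyl C–Si bond; the di-tert-butylsilylene and the cyclopropyl silyl ether are stable to carbonate.

Step 11
Reactants: 14 terminal alkynyl cyclopropane
Product: 15 bridged cis-1-cyclopentenyl-1-siloxy-2-methyl-2-vinylcyclopropane
Conditions: H2 (1 atm), Pd/CaCO3 poisoned with Pb(OAc)2 (Lindlar catalyst), quinoline, hexane/EtOAc, 0 °C
Reagents that add atoms: none
Why: Lindlar semi-hydrogenation of the terminal alkyne to the vinyl group; the tetrasubstituted alkene is not reduced and the product is kept cold and used at once.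

Step 12
Reactants: 15 bridged cis-1-cyclopentenyl-1-siloxy-2-methyl-2-vinylcyclopropane
Product: 16 bridged hydroazulene 5,8-diene (C5=C6 silyl enol ether, C8=C9, quaternary C1)
Conditions: toluene (0.01 M), 2,6-di-tert-butyl-4-methylphenol (trace), base-washed sealed tube, 80 → 110 °C
Reagents that add atoms: none
Why: On heating, 15 undergoes a concerted [3,3]-sigmatropic shift (cis-divinylcyclopropane Cope rearrangement) through the endo-boat array, in which the C6–C8 cyclopropane bond breaks, C10 bonds to C1, and the C5=C6 silyl enol ether and the C8=C9 alkene appear. The closest known reaction type is the thermal rearrangement of cis-2-siloxy-1,2-divinylcyclopropanes to cyclohepta-1,4-dienes, cycloalkenyl partners that end as quaternary carbons included. The seven-membered ring is closed by ring enlargement: the three cyclopropane carbons (C6, C7, C8) and the four atoms C9, C10, C1 and C5 end in one ring, driven by relief of cyclopropane strain and by the siloxy donor on the breaking bond. C1 is the only new stereocentre and is set by relay from the cyclopropane, because C10 can bond only to the face of C1 on which C8 lies. The step needs C10 to arrive anti to the C4 oxygen (the methyl group then ends cis to it); the silicon bridge secures this by holding O6 next to O4 on the β face, which fixes the C6–C8 bond perpendicular to the cyclopentene on the α face, so the only boat within reach is the wanted one. The fully substituted terminus C1 calls for more heat than a plain vinyl case, which is why the cis geometry was secured in steps 8 and 9 and no epimerisation at the cyclopropane is needed.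

Step 13
Reactants: 16 bridged hydroazulene 5,8-diene
Product: 18 4β-hydroxydauc-8-en-6-one (5α-H), via silanol ketone 17 (not isolated)
Conditions: camphorsulfonic acid (cat.), THF/H2O, 0 °C; then HF·pyridine, pyridine, 0 °C → rt
Reagents that add atoms: none
Why: Acid hydrolysis of the silyl enol ether (C-protonation, then loss of silicon from O6) followed by fluoride cleavage of the remaining Si–O bond; C5 should be protonated kinetically on the α face, opposite the angular methyl and the silicon bridge, which gives the trans ring fusion, and base is avoided because the β,γ-unsaturated ketone would conjugate.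

Step 14
Reactants: 18 4β-hydroxydauc-8-en-6-one
Product: 19 dauc-8-ene-4β,6α-diol
Conditions: Me4NBH(OAc)3, MeCN/AcOH 1:1, −30 → −20 °C
Reagents that add atoms: none
Why: Hydroxyl-directed (Evans–Saksena) reduction: the borohydride bound to the C4 oxygen delivers hydride within the molecule to the carbonyl face next to O4, which should place the new hydroxyl α, anti to the C4 oxygen.

Step 15
Reactants: 19 dauc-8-ene-4β,6α-diol; 20 4-acetoxybenzoic acid
Product: 21 6-O-(4-acetoxybenzoyl)dauc-8-ene-4β,6α-diol
Conditions: DCC, DMAP (cat.), CH2Cl2, 0 °C → rt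
Reagents that add atoms: none
Why: Steglich esterification of the secondary C6 alcohol; the tertiary C4 alcohol does not react.

Step 16
Reactants: 21 6-O-(4-acetoxybenzoyl)dauc-8-ene-4β,6α-diol
Product: 22 6α-(4-acetoxybenzoyloxy)-4β-hydroxydauc-8-en-10-one
Conditions: Rh2(cap)4 (dirhodium tetracaprolactamate, 1 mol %), t-BuOOH (70% aq), ClCH2CH2Cl, 40 °C
Reagents that add atoms: tert-butyl hydroperoxide, CC(C)(C)OO
Why: Allylic C–H oxidation by tert-butylperoxyl radicals: the methylene on the CH end of the trisubstituted alkene (C10) should be oxidised to the β-methyl enone, as at C7 of 3-acyloxy-Δ5-steroids, while C7 is deactivated by the neighbouring acyloxy carbon.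

Step 17
Reactants: 22 6α-(4-acetoxybenzoyloxy)-4β-hydroxydauc-8-en-10-one
Product: 23 CNP0210039.1 (6α-(4-hydroxybenzoyloxy)-4β-hydroxydauc-8-en-10-one)
Conditions: pyrrolidine, CH2Cl2, 0 °C → rt
Reagents that add atoms: none
Why: Aminolysis of the aryl acetate; the hindered alkyl benzoate is far slower and the non-ionic base avoids vinylogous elimination of the C6 acyloxy group.

**Compound list**
1 | (S)-terpinen-4-ol | CC1=CC[C@](O)(C(C)C)CC1 | starting material
2 | (S)-terpinen-4-ol triethylsilyl ether | CC1=CC[C@](O[Si](CC)(CC)CC)(C(C)C)CC1 | intermediate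
3 | (3S)-6-oxo-3-(propan-2-yl)-3-(triethylsilyloxy)heptanal | O=CC[C@](O[Si](CC)(CC)CC)(C(C)C)CCC(C)=O | intermediate
4 | (5R)-2-methyl-5-(propan-2-yl)-5-(triethylsilyloxy)cyclopent-1-ene-1-carbaldehyde | CC1=C(C=O)[C@](O[Si](CC)(CC)CC)(C(C)C)CC1 | intermediate
5 | (5R)-5-hydroxy-2-methyl-5-(propan-2-yl)cyclopent-1-ene-1-carbaldehyde | CC1=C(C=O)[C@](O)(C(C)C)CC1 | intermediate
6 | (±)-4-(trimethylsilyl)but-3-yn-2-ol | CC(O)C#C[Si](C)(C)C | starting material
7 | (±)-4-(trimethylsilyl)but-3-yn-2-yl methanesulfonate | CC(OS(C)(=O)=O)C#C[Si](C)(C)C | intermediate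
8 | [1-(trimethylsilyl)buta-1,2-dien-1-yl]indium iodide methanesulfonate (allenylindium reagent, not isolated) | CC=C=C([Si](C)(C)C)[In](I)OS(C)(=O)=O | intermediate
9 | (1R)-2-[1-hydroxy-2-methyl-4-(trimethylsilyl)but-3-yn-1-yl]-3-methyl-1-(propan-2-yl)cyclopent-2-en-1-ol (side-chain centres as mixture) | CC1=C(C(O)C(C)C#C[Si](C)(C)C)[C@](O)(C(C)C)CC1 | intermediate
10 | 1-[(5R)-5-hydroxy-2-methyl-5-(propan-2-yl)cyclopent-1-en-1-yl]-2-methyl-4-(trimethylsilyl)but-3-yn-1-one (C8 epimers) | CC1=C(C(=O)C(C)C#C[Si](C)(C)C)[C@](O)(C(C)C)CC1 | intermediate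
11 | C4-O-[di-tert-butyl(trifluoromethanesulfonyloxy)silyl] ether of 10 (not isolated) | CC1=C(C(=O)C(C)C#C[Si](C)(C)C)[C@](O[Si](OS(=O)(=O)C(F)(F)F)(C(C)(C)C)C(C)(C)C)(C(C)C)CC1 | intermediate
12 | O4,O6-di-tert-butylsilylene-bridged (E)-dienol ether of 10 (six-membered O–Si–O ring; exocyclic C6=C8 with methyl cis to O6 and silylalkynyl cis to the cyclopentene) | CC1=C2/C(=C(/C)C#C[Si](C)(C)C)O[Si](C(C)(C)C)(C(C)(C)C)O[C@@]2(C(C)C)CC1 | intermediate
13 | bridged spiro siloxycyclopropane (C7 methylene across C6–C8; silylalkynyl on C8 cis to the cyclopentenyl on C6; C8 on the α face) | C[C@]1(C#C[Si](C)(C)C)C[C@]12O[Si](C(C)(C)C)(C(C)(C)C)O[C@@]3(C(C)C)CCC(C)=C23 | intermediate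
14 | terminal alkyne (13 without the trimethylsilyl group) | C[C@]1(C#C)C[C@]12O[Si](C(C)(C)C)(C(C)(C)C)O[C@@]3(C(C)C)CCC(C)=C23 | intermediate
15 | bridged cis-1-cyclopentenyl-1-siloxy-2-methyl-2-vinylcyclopropane (Cope precursor) | C[C@]1(C=C)C[C@]12O[Si](C(C)(C)C)(C(C)(C)C)O[C@@]3(C(C)C)CCC(C)=C23 | intermediate
16 | bridged hydroazulene 5,8-diene (C5=C6 silyl enol ether tied to O4; C8=C9; C1 methyl cis to O4) | CC1=CC[C@@]2(C)CC[C@]3(C(C)C)O[Si](C(C)(C)C)(C(C)(C)C)OC(C1)=C23 | intermediate
17 | 4β-[di-tert-butyl(hydroxy)silyloxy]dauc-8-en-6-one, 5α-H (not isolated) | CC1=CC[C@@]2(C)CC[C@@](O[Si](O)(C(C)(C)C)C(C)(C)C)(C(C)C)[C@@H]2C(=O)C1 | intermediate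
18 | 4β-hydroxydauc-8-en-6-one (trans-fused, 5α-H) | CC1=CC[C@@]2(C)CC[C@@](O)(C(C)C)[C@@H]2C(=O)C1 | intermediate
19 | dauc-8-ene-4β,6α-diol | CC1=CC[C@@]2(C)CC[C@@](O)(C(C)C)[C@@H]2[C@@H](O)C1 | intermediate
20 | 4-acetoxybenzoic acid | CC(=O)Oc1ccc(cc1)C(=O)O | starting material
21 | 6-O-(4-acetoxybenzoyl)dauc-8-ene-4β,6α-diol | CC1=CC[C@@]2(C)CC[C@@](O)(C(C)C)[C@@H]2[C@@H](OC(=O)c2ccc(OC(C)=O)cc2)C1 | intermediate
22 | 6α-(4-acetoxybenzoyloxy)-4β-hydroxydauc-8-en-10-one | CC1=CC(=O)[C@@]2(C)CC[C@@](O)(C(C)C)[C@@H]2[C@@H](OC(=O)c2ccc(OC(C)=O)cc2)C1 | intermediate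
23 | CNP0210039.1, 6α-(4-hydroxybenzoyloxy)-4β-hydroxydauc-8-en-10-one | CC1=CC(=O)[C@@]2(C)CC[C@@](O)(C(C)C)[C@@H]2[C@@H](OC(=O)c2ccc(O)cc2)C1 | target

**Step count**
Total steps: 17 (16 in the main line plus the mesylation of 6, step 5).
Longest linear sequence: 16 steps (1 → 23 through steps 1–4 and 6–17).

**Steps most likely to fail**

1. Step 12 (Cope rearrangement). The vinyl arm has to pass under the C4 isopropyl group to reach C1, so the boat may be reached too slowly. Homolysis of the donor-substituted C6–C8 bond and 1,5-hydrogen shifts could then compete at the temperature needed. Fallback: make the C1–C10 bond by an anionic oxy-Cope rearrangement and close the ring by metathesis. It sets out from 5. Asymmetric allylation with B-allyldiisopinocampheylborane (the antipode that gives the (S)-carbinol) should give the (S)-allyl carbinol diol F1. Its dipotassium salt (KH, THF) should rearrange with potassium bridging O4 and O6, which holds the carbinol oxygen on the β face and the allyl arm on the α face, so that the allyl terminus bonds to C1 anti to O4. A cold acidic quench then gives the hydroxy aldehyde with quaternary C1, F2. Addition of 2-methylallylmagnesium chloride gives the diene diol F3 (C6 epimers). Ring-closing metathesis with the second-generation Grubbs catalyst closes C8=C9 to the C6-epimeric dauc-8-ene-4,6-diols F4. Dess–Martin oxidation of the secondary alcohol comes back to the route at 18.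

2. Step 9 (cyclopropanation). Methylene transfer to a hindered, alkyne-conjugated tetrasubstituted enol ether may be slow, and attack on the cyclopentene alkene or on the wrong face could compete. Fallback: use the free C4 hydroxyl as a directing group in place of the bridge. It sets out from 10. KN(SiMe3)2 (2 equiv) and tert-butyldimethylsilyl chloride should silylate only the enolate oxygen to give the (E)-TBS dienol ether with free C4 hydroxyl, F5. The zinc alkoxide of F5 should deliver methylene (Et2Zn/CH2I2) to the enol ether face syn to O4, which leads to the same cyclopropane configuration in the hydroxy TBS cyclopropane F6. K2CO3/MeOH gives the terminal alkyne F7, and Lindlar reduction gives the untethered cis-divinylcyclopropane F8. Its Cope rearrangement (toluene, heat, with the O4–H···O6 hydrogen bond in place of the bridge) should give the TBS enol ether diene F9. HF·pyridine then comes back to the route at 18.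

3. Step 16 (allylic oxidation). Hydrogen abstraction may be poorly site-selective (C7 or the C8 methyl instead of C10), or over-oxidation may occur. Fallback: place the oxygen by a 1,3-transposition. It sets out from 21. mCPBA gives the 8,9-epoxide F10. Sodium phenylselenide (PhSeSePh, NaBH4, EtOH) should open it at the secondary carbon C9 to the hydroxy selenide F11; the phenolic acetate is expected to be lost here by ethanolysis. H2O2 oxidation and selenoxide syn-elimination, which can only run towards C10, should give the tertiary allylic alcohol F12 (C8–OH, C9=C10). Pyridinium chlorochromate, C5H5NH[CrO3Cl], then effects the oxidative 1,3-transposition (Babler–Dauben) to the 8-en-10-one. As the phenol is already free, this comes back to the route at 23.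

**Further compounds**
F1 | step 12 | (S)-allyl carbinol diol | CC1=C([C@@H](O)CC=C)[C@](O)(C(C)C)CC1
F2 | step 12 | hydroxy aldehyde with quaternary C1 (allyl α, methyl β, 5α-H) | C=CC[C@@]1(C)CC[C@@](O)(C(C)C)[C@@H]1C=O
F3 | step 12 | diene diol (C6 epimers) | C=CC[C@@]1(C)CC[C@@](O)(C(C)C)[C@@H]1C(O)CC(C)=C
F4 | step 12 | C6-epimeric dauc-8-ene-4,6-diols | CC1=CC[C@@]2(C)CC[C@@](O)(C(C)C)[C@@H]2C(O)C1
F5 | step 9 | (E)-TBS dienol ether with free C4 hydroxyl | CC1=C(/C(O[Si](C)(C)C(C)(C)C)=C(/C)C#C[Si](C)(C)C)[C@](O)(C(C)C)CC1
F6 | step 9 | hydroxy TBS cyclopropane | C[C@]1(C#C[Si](C)(C)C)C[C@@]1(O[Si](C)(C)C(C)(C)C)C1=C(C)CC[C@@]1(O)C(C)C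
F7 | step 9 | terminal alkyne | C[C@]1(C#C)C[C@@]1(O[Si](C)(C)C(C)(C)C)C1=C(C)CC[C@@]1(O)C(C)C
F8 | step 9 | untethered cis-divinylcyclopropane | C[C@]1(C=C)C[C@@]1(O[Si](C)(C)C(C)(C)C)C1=C(C)CC[C@@]1(O)C(C)C
F9 | step 9 | TBS enol ether diene | CC1=CC[C@@]2(C)CC[C@@](O)(C(C)C)C2=C(O[Si](C)(C)C(C)(C)C)C1
F10 | step 16 | 8,9-epoxide (epoxide epimers) | CC13OC3C[C@@]2(C)CC[C@@](O)(C(C)C)[C@@H]2[C@@H](OC(=O)c2ccc(OC(C)=O)cc2)C1
F11 | step 16 | hydroxy selenide (phenol free) | CC1(O)C([Se]c2ccccc2)C[C@@]2(C)CC[C@@](O)(C(C)C)[C@@H]2[C@@H](OC(=O)c2ccc(O)cc2)C1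
F12 | step 16 | tertiary allylic alcohol | CC1(O)C=C[C@@]2(C)CC[C@@](O)(C(C)C)[C@@H]2[C@@H](OC(=O)c2ccc(O)cc2)C1
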